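If the catalyst could not tell the hands apart, 50% conversion would find left-handed substrate at 25.0%. That mirror case is my zero of scale, since no reading shows the right-handed substrate.

| setting | north | south-east | flask |
|---|---|---|---|
| left-handed substrate | 47 mM | 47 mM | 47 mM |
| right-handed substrate | 47 mM | 47 mM | 47 mM |
| coupling partner | 3 equiv | 3 equiv | 3.00 equiv |
| free catalyst | 0.048 mol% | 0.19 mol% | 0.096 mol% |
| impurity | 5 µM | 5 µM | 5.0 µM |
| remark | run made earlier | run made earlier |  |

| run | time / min | left-handed product / % | left-handed substrate / % |
|---|---|---|---|
| north | 5.00 | 13 | 37 |
| north | 10.0 | 19 | 32 |
| north | 15.0 | 22 | 28 |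
| north | 20.0 | 23 | 25 |
| north | 25.0 | 27 | 23 |
| south-east | 2.00 | 23 | 30 |
| south-east | 6.00 | 33 | 13 |
| south-east | 12.0 | 46 | 8 |
| south-east | 15.0 | 45 | 8 |
| south-east | 25.0 | 49 | 5 |

(standard deviation of a reading: 1.5 percentage points)

- free catalyst is single-handed; left-handed substrate and right-handed substrate are mirror images of each other, charged as a racemate, each of them at the stated concentration

* factor on the rate of making left-handed product when 50% of the left-handed substrate and right-handed substrate together are converted if free catalyst is charged twice over
* factor on the rate when 50% of the left-handed substrate and right-handed substrate together are converted if free catalyst is charged at 1 mol% instead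

At equal composition the rate follows the working catalyst, so I keep books on that. The flask charges 45.1 µM of free catalyst. The first entry is the impurity: c(impurity) is 5.0 µM, and I let it take its equal of free catalyst, 11.1% of the charge.

The second entry is fading. South-east's left-handed substrate loses a fraction 0.209 /min early but 0.0362 /min late, which I read as catalyst leaving its round. If it leaves at a fixed fraction per minute, while conversion also goes with working catalyst, then a given conversion costs the same µM at any charge.

Near my level, north loses 0.0220 /min, so south-east runs 9.50 times as fast on 89.3 µM against 22.6 µM. The rate goes as charge minus the catalyst lost by that conversion, and this loss is the toll, 14.7 µM, a rough reading given the scatter of 1.5 percentage points.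

By my reckoning the flask's books at 50% conversion then read: 5.0 µM to impurity, 9.70 µM faded, 30.4 µM working. Doubling gives 2.48 and 1 mol% gives 15.0. I commit to these but expect them to be low, betting that a single-handed catalyst favours the left-handed substrate, which would put the level deeper and the toll higher.

The forecast gives 2.4 and 15 as values, expecting that the “excess order should fade at high loading”.

The flask gives 3.70 and 26.5.

    free catalyst + impurity → spent catalyst (k = 20200 /M/s)
    free catalyst ⇌ dormant form (K = 26.0, k = 9.88 × 10⁻⁴ /s)
    coupling partner + free catalyst + left-handed substrate → free catalyst + left-handed product (k = 449 /M²/s)
    coupling partner + free catalyst + right-handed substrate → free catalyst + right-handed product (k = 128 /M²/s)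

A doubling factor of 3.70 means a toll of 28.4 µM, more than my 14.7 µM. Carried to a charge of 1 mol%, that toll gives 26.4 against the 26.5 the flask gives. Beyond the impurity's 5.0 µM, the toll is free catalyst gone to dormant form: with that step removed, the apparent order in free catalyst falls from 2.7 to 1.1.

Readings and results come from a simulation with made-up constants; the scatter is artificial.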